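**Retrosynthetic overview**
- Feature: the indole C3–C3a bond is an edge of the 21-membered ring (C3 carries the CH2CH2NH arm, C5 the ether oxygen to C8). Building the pyrrole ring (C3–C3a and N1–C2) from a 2-iodoaniline and a tethered triethylsilyl alkyne therefore closes the macrocycle in the same event; both rings form together and last, the benzene rings are bought.
- Seco compound: 7,9-acetonide, ring A phenol as triisopropylsilyl ether, 4-amino-3-iodophenyl ether at C8. Its C7–C8 bond comes from an Evans syn-aldol of an (R)-oxazolidinone (3-iodo-4-nitrophenoxy)acetate with the ring A aldehyde, then Mitsunobu inversion at C7 to the erythro (7R,8S) array.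
- Ring A aldehyde: 5-hydroxyvanillin, allyl block on the more acidic 4-OH, Chan–Lam O-arylation of O3 with the preformed cinnamamide boronic acid, then allyl exchanged for triisopropylsilyl.
- End: dilute HCl removes the acetonide and the C2 silyl group; buffered fluoride frees the phenol.

Key step: step 13

Remark: C7 = benzylic carbinol carbon, C8 = aryloxy methine, C9 = CH2OH carbon; ArA = 3-methoxy-4-[(triisopropylsilyl)oxy]-5-(4-{(1E)-3-oxo-3-[(4-(triethylsilyl)but-3-yn-1-yl)amino]prop-1-en-1-yl}phenoxy)phenyl; all five starting materials are assumed to be catalogue compounds.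

**Step 1**
Reactants: 1 but-3-yn-1-amine
Product: 4 4-(triethylsilyl)but-3-yn-1-amine, via dilithio amine 2 (not isolated), via bis-silyl amine 3 (not isolated)
Conditions: n-BuLi (2.1 equiv), THF, −78 → 0 °C; Et3SiCl (2.1 equiv), 0 °C → rt; then H2O, rt
Reagents that add atoms: chlorotriethylsilane, CC[Si](Cl)(CC)CC
Why: Deprotonation at the alkyne C–H and at nitrogen followed by silylation of both sites (alkynyl C-silylation with transient N-silyl protection) should give the bis-silyl amine, whose N–Si bond hydrolyses on aqueous work-up while the C(sp)–Si bond stays.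

**Step 2**
Reactants: 4 4-(triethylsilyl)but-3-yn-1-amine; 5 (E)-3-(4-boronophenyl)prop-2-enoic acid
Product: 6 {4-[(1E)-3-oxo-3-{[4-(triethylsilyl)but-3-yn-1-yl]amino}prop-1-en-1-yl]phenyl}boronic acid
Conditions: EDC·HCl, HOBt, iPr2NEt, DMF, 0 °C → rt
Reagents that add atoms: none
Why: Carbodiimide amide coupling through the hydroxybenzotriazole ester should acylate the primary amine; the arylboronic acid and the silyl alkyne are spectators and the E alkene is not touched.

**Step 3**
Reactants: 7 3,4-dihydroxy-5-methoxybenzaldehyde (5-hydroxyvanillin)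
Product: 8 3-hydroxy-5-methoxy-4-(prop-2-en-1-yloxy)benzaldehyde
Conditions: allyl bromide (1.1 equiv), NaHCO3, DMF, 40 °C
Reagents that add atoms: allyl bromide, C=CCBr
Why: Williamson etherification with a weak base should alkylate only the 4-OH, the more acidic phenol (para to the formyl group); this blocks the oxygen that would otherwise be arylated, and an allyl ether, unlike a silyl ether, cannot migrate to the neighbouring phenol.

**Step 4**
Reactants: 8 3-hydroxy-5-methoxy-4-(prop-2-en-1-yloxy)benzaldehyde; 6 cinnamamide boronic acid (1.5 equiv)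
Product: 9 (E)-3-{4-[5-formyl-3-methoxy-2-(prop-2-en-1-yloxy)phenoxy]phenyl}-N-[4-(triethylsilyl)but-3-yn-1-yl]prop-2-enamide
Conditions: Cu(OAc)2 (1 equiv, kept divalent by air), pyridine, 4 Å molecular sieves, CH2Cl2, dry air, rt
Reagents that add atoms: none
Why: Chan–Lam–Evans O-arylation (transmetalation of the arylboronic acid to copper, C–O reductive elimination) should join the only free phenol, O3, to ring B at room temperature, which leaves the ring A aldehyde free and generates no fluoride or strong base that would harm the silyl alkyne.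

**Step 5**
Reactants: 9 allyl ether
Product: 10 (E)-3-[4-(5-formyl-2-hydroxy-3-methoxyphenoxy)phenyl]-N-[4-(triethylsilyl)but-3-yn-1-yl]prop-2-enamide
Conditions: Pd(PPh3)4 (5 mol %), morpholine, THF, rt
Reagents that add atoms: none
Why: Tsuji–Trost deallylation: zerovalent palladium ionizes the aryl allyl ether to a π-allyl complex that morpholine traps, which should free the phenol without affecting the aldehyde, the cinnamamide or the silyl alkyne (no aryl halide is present yet).

**Step 6**
Reactants: 10 phenol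
Product: 11 (E)-3-(4-{5-formyl-3-methoxy-2-[(triisopropylsilyl)oxy]phenoxy}phenyl)-N-[4-(triethylsilyl)but-3-yn-1-yl]prop-2-enamide (ArA–CHO)
Conditions: iPr3SiCl, imidazole, DMF, rt → 40 °C
Reagents that add atoms: chlorotriisopropylsilane, CC(C)[Si](Cl)(C(C)C)C(C)C
Why: Imidazole-promoted O-silylation of the acidic phenol should install the group that can later be removed with fluoride under conditions the finished macrocycle tolerates.

**Step 7**
Reactants: 12 3-iodo-4-nitrophenol; 13 (4R)-4-benzyl-3-(chloroacetyl)-1,3-oxazolidin-2-one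
Product: 14 (4R)-4-benzyl-3-[(3-iodo-4-nitrophenoxy)acetyl]-1,3-oxazolidin-2-one
Conditions: K2CO3, NaI (cat.), acetone, rt → 40 °C
Reagents that add atoms: none
Why: Williamson alkylation of the nitrophenoxide by the α-chloro imide (iodide-assisted SN2) should give the glycolate imide that carries the future indole benzene ring with nitrogen and iodine already in place.

**Step 8**
Reactants: 14 glycolate imide (1.3 equiv); 11 ArA–CHO
Product: 17 (4R)-4-benzyl-3-[(2R,3S)-3-ArA-3-hydroxy-2-(3-iodo-4-nitrophenoxy)propanoyl]-1,3-oxazolidin-2-one, via boron enolate 15 (not isolated), via boron aldolate 16 (not isolated)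
Conditions: Bu2BOTf, iPr2NEt, CH2Cl2, −78 → 0 °C; then 11, −78 → 0 °C; pH 7 buffer, MeOH, 30% H2O2, 0 °C
Reagents that add atoms: none
Why: Evans syn-aldol: the Z boron enolate should add through a Zimmerman–Traxler chair on the face away from the benzyl group of the (R)-auxiliary, giving the (2R,3S) syn pair, that is C8 with the spatial arrangement of the target and C7 as its epimer; amide N–H, silyl groups, nitro group and aryl iodide are inert to the boron enolate.

**Step 9**
Reactants: 17 syn-aldol adduct
Product: 18 (4R)-4-benzyl-3-[(2R,3R)-3-ArA-2-(3-iodo-4-nitrophenoxy)-3-(4-nitrobenzoyloxy)propanoyl]-1,3-oxazolidin-2-one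
Conditions: 4-nitrobenzoic acid, PPh3, DIAD, THF, 0 °C → rt
Reagents that add atoms: 4-nitrobenzoic acid, O=C(O)c1ccc(cc1)[N+](=O)[O-]
Why: Mitsunobu inversion: the benzylic C7 hydroxyl is activated as its oxyphosphonium and displaced by 4-nitrobenzoate in an SN2 reaction, which should turn the syn (threo) array into the anti (erythro) one with C7 = R in target locants; the imide α-hydrogen lies in the carbonyl plane (allylic strain), which disfavours elimination.

**Step 10**
Reactants: 18 nitrobenzoate imide
Product: 19 (1R,2S)-1-ArA-2-(3-iodo-4-nitrophenoxy)propane-1,3-diol (erythro)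
Conditions: LiBH4, MeOH (additive), THF, 0 °C → rt
Reagents that add atoms: none
Why: Borohydride reduction (reductive removal of an Evans auxiliary) should cleave the N-acyl oxazolidinone to the C9 primary alcohol and the activated benzoate to the C7 alcohol; nitroarene, aryl iodide, cinnamamide and silyl groups are not reduced and neither stereocentre is touched.

**Step 11**
Reactants: 19 erythro diol
Product: 20 (4R,5S)-4-ArA-5-(3-iodo-4-nitrophenoxy)-2,2-dimethyl-1,3-dioxane (trans)
Conditions: 2,2-dimethoxypropane, PPTS (cat.), CH2Cl2, rt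
Reagents that add atoms: 2,2-dimethoxypropane, COC(C)(C)OC
Why: Acid-catalysed transketalization should tie O7 and O9, the only diol, into the six-membered acetonide; the erythro diol gives the trans-4,5-disubstituted dioxane with both groups equatorial.

**Step 12**
Reactants: 20 nitro acetonide
Product: 21 2-iodo-4-{[(4R,5S)-4-ArA-2,2-dimethyl-1,3-dioxan-5-yl]oxy}aniline (seco compound)
Conditions: Fe powder, NH4Cl, EtOH–H2O 4:1, 70 °C
Reagents that add atoms: none
Why: Béchamp-type iron reduction in buffered aqueous ethanol should reduce the nitro group to the aniline by electron transfer and leave the aryl iodide, alkene, silyl alkyne, acetonide and aryl silyl ether alone.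

**Step 13**
Reactants: 21 seco 2-iodoaniline silylalkyne amide
Product: 22 protected macrocycle: the target with 7,9-O-isopropylidene (7R,8S), ring A O-triisopropylsilyl and indole C2-triethylsilyl groups
Conditions: Pd(OAc)2 (0.3 equiv), 1,1'-bis(di-tert-butylphosphino)ferrocene (0.4 equiv), Et3N (3 equiv), toluene–MeCN 1:1, 1 mM (slow addition of 21), 85 °C
Reagents that add atoms: none
Why: Zerovalent palladium, formed in the flask from Pd(OAc)2 and the bulky bisphosphine, inserts into the aryl–iodine bond; the tethered alkyne then inserts syn with the aryl carbon bonding to the alkyne carbon remote from silicon, the aniline nitrogen displaces iodide on palladium to give a six-membered azapalladacycle, and C–N reductive elimination forms N1–C2 and returns zerovalent palladium. The closest known reaction type is the Larock indole heteroannulation of a 2-iodoaniline with a triethylsilyl alkyne, run here as a macrocyclization. The 21-membered ring closes in the intramolecular carbopalladation in the exo-dig mode (only the carbon that becomes C3 enters the large ring), and the pyrrole ring closes at the C–N reductive elimination. No stereocentre is formed, and C7 and C8 are not touched. The step needs regioselective insertion, secured by the bulky triethylsilyl group, which takes the position next to palladium and so ends at C2, and ring closure over oligomerization, secured by 1 mM concentration with slow addition and by a tether of few rotatable bonds (diaryl ether, E-cinnamamide, two methylenes). The alkyne should insert faster than the conjugated alkene, and the acetonide, the aryl silyl ether and the secondary amide are inert to the amine base.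

**Step 14**
Reactants: 22 protected macrocycle
Product: 24 ring A O-triisopropylsilyl ether of the target (free 7,9-diol and indole C2–H), via silylindole diol 23 (not isolated)
Conditions: 2 M aq. HCl–THF 1:4, rt → 40 °C
Reagents that add atoms: none
Why: Aqueous acid should hydrolyse the isopropylidene ketal and then protonate the 2-silylindole at C2 (ipso attack, cation β to silicon) so that the triethylsilyl group is lost (protodesilylation of a 2-silylindole); the aryl silyl ether survives dilute HCl and, with the phenol still capped and the β-aryloxy group withdrawing, the benzylic C7–O bond should not ionize, so C7 keeps its configuration.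

**Step 15**
Reactants: 24 O-triisopropylsilyl ether of the target
Product: 25 CNP0276372.1 (target, 7R,8S)
Conditions: Bu4NF (1.2 equiv), AcOH (1.2 equiv), THF, 0 °C
Reagents that add atoms: none
Why: Fluoride attack at silicon (silyl ether cleavage) should release the ring A phenol; acetic acid buffers the phenoxide so that the p-hydroxybenzyl alcohol is not exposed to base, and nothing else in the molecule is fluoride-labile at this stage.

**Compound list**
1 | but-3-yn-1-amine | NCCC#C | starting material
2 | N,C-dilithio but-3-yn-1-amine (lithium amide acetylide) | [Li]NCCC#C[Li] | intermediate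
3 | N-(triethylsilyl)-4-(triethylsilyl)but-3-yn-1-amine | CC[Si](CC)(CC)NCCC#C[Si](CC)(CC)CC | intermediate
4 | 4-(triethylsilyl)but-3-yn-1-amine | NCCC#C[Si](CC)(CC)CC | intermediate
5 | (E)-3-(4-boronophenyl)prop-2-enoic acid | OB(O)c1ccc(/C=C/C(=O)O)cc1 | starting material
6 | {4-[(1E)-3-oxo-3-{[4-(triethylsilyl)but-3-yn-1-yl]amino}prop-1-en-1-yl]phenyl}boronic acid | OB(O)c1ccc(/C=C/C(=O)NCCC#C[Si](CC)(CC)CC)cc1 | intermediate
7 | 3,4-dihydroxy-5-methoxybenzaldehyde | COc1cc(C=O)cc(O)c1O | starting material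
8 | 3-hydroxy-5-methoxy-4-(prop-2-en-1-yloxy)benzaldehyde | COc1cc(C=O)cc(O)c1OCC=C | intermediate
9 | (E)-3-{4-[5-formyl-3-methoxy-2-(prop-2-en-1-yloxy)phenoxy]phenyl}-N-[4-(triethylsilyl)but-3-yn-1-yl]prop-2-enamide | COc1cc(C=O)cc(Oc2ccc(/C=C/C(=O)NCCC#C[Si](CC)(CC)CC)cc2)c1OCC=C | intermediate
10 | (E)-3-[4-(5-formyl-2-hydroxy-3-methoxyphenoxy)phenyl]-N-[4-(triethylsilyl)but-3-yn-1-yl]prop-2-enamide | COc1cc(C=O)cc(Oc2ccc(/C=C/C(=O)NCCC#C[Si](CC)(CC)CC)cc2)c1O | intermediate
11 | (E)-3-(4-{5-formyl-3-methoxy-2-[(triisopropylsilyl)oxy]phenoxy}phenyl)-N-[4-(triethylsilyl)but-3-yn-1-yl]prop-2-enamide (ArA–CHO) | COc1cc(C=O)cc(Oc2ccc(/C=C/C(=O)NCCC#C[Si](CC)(CC)CC)cc2)c1O[Si](C(C)C)(C(C)C)C(C)C | intermediate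
12 | 3-iodo-4-nitrophenol | Oc1ccc([N+](=O)[O-])c(I)c1 | starting material
13 | (4R)-4-benzyl-3-(chloroacetyl)-1,3-oxazolidin-2-one | O=C(CCl)N1[C@H](Cc2ccccc2)COC1=O | starting material
14 | (4R)-4-benzyl-3-[(3-iodo-4-nitrophenoxy)acetyl]-1,3-oxazolidin-2-one | O=C(COc1ccc([N+](=O)[O-])c(I)c1)N1[C@H](Cc2ccccc2)COC1=O | intermediate
15 | Z-dibutylboron enolate of 14 | CCCCB(CCCC)O/C(=C\Oc1ccc([N+](=O)[O-])c(I)c1)N1[C@H](Cc2ccccc2)COC1=O | intermediate
16 | O-dibutylboryl aldolate of 17 | COc1cc(cc(Oc2ccc(/C=C/C(=O)NCCC#C[Si](CC)(CC)CC)cc2)c1O[Si](C(C)C)(C(C)C)C(C)C)[C@H](OB(CCCC)CCCC)[C@@H](Oc3ccc([N+](=O)[O-])c(I)c3)C(=O)N4[C@H](Cc5ccccc5)COC4=O | intermediate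
17 | (4R)-4-benzyl-3-[(2R,3S)-3-ArA-3-hydroxy-2-(3-iodo-4-nitrophenoxy)propanoyl]-1,3-oxazolidin-2-one | COc1cc(cc(Oc2ccc(/C=C/C(=O)NCCC#C[Si](CC)(CC)CC)cc2)c1O[Si](C(C)C)(C(C)C)C(C)C)[C@H](O)[C@@H](Oc3ccc([N+](=O)[O-])c(I)c3)C(=O)N4[C@H](Cc5ccccc5)COC4=O | intermediate
18 | (4R)-4-benzyl-3-[(2R,3R)-3-ArA-2-(3-iodo-4-nitrophenoxy)-3-(4-nitrobenzoyloxy)propanoyl]-1,3-oxazolidin-2-one | COc1cc(cc(Oc2ccc(/C=C/C(=O)NCCC#C[Si](CC)(CC)CC)cc2)c1O[Si](C(C)C)(C(C)C)C(C)C)[C@@H](OC(=O)c6ccc(cc6)[N+](=O)[O-])[C@@H](Oc3ccc([N+](=O)[O-])c(I)c3)C(=O)N4[C@H](Cc5ccccc5)COC4=O | intermediate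
19 | (1R,2S)-1-ArA-2-(3-iodo-4-nitrophenoxy)propane-1,3-diol | COc1cc(cc(Oc2ccc(/C=C/C(=O)NCCC#C[Si](CC)(CC)CC)cc2)c1O[Si](C(C)C)(C(C)C)C(C)C)[C@@H](O)[C@@H](Oc3ccc([N+](=O)[O-])c(I)c3)CO | intermediate
20 | (4R,5S)-4-ArA-5-(3-iodo-4-nitrophenoxy)-2,2-dimethyl-1,3-dioxane | COc1cc(cc(Oc2ccc(/C=C/C(=O)NCCC#C[Si](CC)(CC)CC)cc2)c1O[Si](C(C)C)(C(C)C)C(C)C)[C@H]3OC(C)(C)OC[C@@H]3Oc4ccc([N+](=O)[O-])c(I)c4 | intermediate
21 | 2-iodo-4-{[(4R,5S)-4-ArA-2,2-dimethyl-1,3-dioxan-5-yl]oxy}aniline | COc1cc(cc(Oc2ccc(/C=C/C(=O)NCCC#C[Si](CC)(CC)CC)cc2)c1O[Si](C(C)C)(C(C)C)C(C)C)[C@H]3OC(C)(C)OC[C@@H]3Oc4ccc(N)c(I)c4 | intermediate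
22 | protected macrocycle (7,9-acetonide, O-triisopropylsilyl, C2-triethylsilyl) | COc1cc2cc(c1O[Si](C(C)C)(C(C)C)C(C)C)Oc1ccc(cc1)/C=C/C(=O)NCCc1c([Si](CC)(CC)CC)[nH]c3ccc(cc13)O[C@H]4COC(C)(C)O[C@H]24 | intermediate
23 | macrocyclic 7,9-diol with O-triisopropylsilyl and C2-triethylsilyl groups | COc1cc2cc(c1O[Si](C(C)C)(C(C)C)C(C)C)Oc1ccc(cc1)/C=C/C(=O)NCCc1c([Si](CC)(CC)CC)[nH]c3ccc(cc13)O[C@@H](CO)[C@@H]2O | intermediate
24 | ring A O-triisopropylsilyl ether of the target | COc1cc2cc(c1O[Si](C(C)C)(C(C)C)C(C)C)Oc1ccc(cc1)/C=C/C(=O)NCCc1c[nH]c3ccc(cc13)O[C@@H](CO)[C@@H]2O | intermediate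
25 | CNP0276372.1 | COc1cc2cc(c1O)Oc1ccc(cc1)/C=C/C(=O)NCCc1c[nH]c3ccc(cc13)O[C@@H](CO)[C@@H]2O | target

**Step count and risks**
Total number of steps: 15. Longest linear sequence: 13 steps (steps 1, 2, 4, 5, 6, 8, 9, 10, 11, 12, 13, 14, 15).

Steps most likely to fail:

1. Step 13. Intermolecular carbopalladation (oligomer formation), hydrodehalogenation of the arylpalladium iodide, or insertion into the cinnamamide alkene may outrun the 21-membered ring closure. The fallback sets out from 21 and comes back at 22; it changes the nitrogen partner to an acetanilide, so that an anionic amidate rather than a neutral amine binds palladium, and uses a full equivalent of palladium. Compound 21 with Ac2O and pyridine should give the N-acetyl-2-iodoanilide F1. F1 with Pd(OAc)2 (1.1 equiv), 1,1'-bis(di-tert-butylphosphino)ferrocene (1.3 equiv) and Et3N in toluene–MeCN at 110 °C and 1 mM should give the N-acetyl-2-(triethylsilyl)indole macrocycle F2. NH3 in MeOH at rt should then remove the activated N-acetyl group and give 22.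

2. Step 9. Elimination from the benzylic oxyphosphonium toward the α-aryloxy cinnamoyl imide, or ionization at the benzylic carbon with loss of stereochemical fidelity, may compete with the SN2 displacement. The fallback sets out from 11 (with 12) and comes back at 19; it forms the C8–O bond by inversion and leaves C7 as set by the aldol. (S)-4-Benzyl-1,3-oxazolidin-2-one is N-acylated (n-BuLi, bromoacetyl bromide, THF, −78 °C) to (4S)-4-benzyl-3-(bromoacetyl)-1,3-oxazolidin-2-one F3. Its boron enolate (Bu2BOTf, Et3N, CH2Cl2, −78 °C) should add to 11 to give the (2S,3R) syn-bromohydrin imide F4. Cesium 3-iodo-4-nitrophenoxide (from 12 and Cs2CO3, DMF, rt) should displace bromide with inversion at C8 to give the (2R,3R) anti aryloxy imide F5, and LiBH4 in THF should cleave the auxiliary to give 19.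

3. Step 4. Protodeboronation or oxidative homocoupling of the boronic acid, or copper-mediated oxidation of the electron-rich phenol, may outpace C–O bond formation. The fallback sets out from 8 (with 4) and comes back at 9; it reverses the polarity of the ring B partner. (E)-3-(4-Iodophenyl)prop-2-enoic acid and 4 (EDC·HCl, HOBt) should give the iodo cinnamamide (E)-3-(4-iodophenyl)-N-[4-(triethylsilyl)but-3-yn-1-yl]prop-2-enamide F6. An Ullmann-type coupling of F6 with 8 (CuI 10 mol %, N,N-dimethylglycine, Cs2CO3, dioxane, 90 °C) should then give 9.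

**Further compounds**
F1 | step 13 | N-{2-iodo-4-{[(4R,5S)-4-ArA-2,2-dimethyl-1,3-dioxan-5-yl]oxy}phenyl}acetamide | COc1cc(cc(Oc2ccc(/C=C/C(=O)NCCC#C[Si](CC)(CC)CC)cc2)c1O[Si](C(C)C)(C(C)C)C(C)C)[C@H]3OC(C)(C)OC[C@@H]3Oc4ccc(NC(C)=O)c(I)c4
F2 | step 13 | N1-acetyl derivative of protected macrocycle 22 | COc1cc2cc(c1O[Si](C(C)C)(C(C)C)C(C)C)Oc1ccc(cc1)/C=C/C(=O)NCCc1c([Si](CC)(CC)CC)n(C(C)=O)c3ccc(cc13)O[C@H]4COC(C)(C)O[C@H]24
F3 | step 9 | (4S)-4-benzyl-3-(bromoacetyl)-1,3-oxazolidin-2-one | O=C(CBr)N1[C@@H](Cc2ccccc2)COC1=O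
F4 | step 9 | (4S)-4-benzyl-3-[(2S,3R)-3-ArA-2-bromo-3-hydroxypropanoyl]-1,3-oxazolidin-2-one | COc1cc(cc(Oc2ccc(/C=C/C(=O)NCCC#C[Si](CC)(CC)CC)cc2)c1O[Si](C(C)C)(C(C)C)C(C)C)[C@@H](O)[C@H](Br)C(=O)N4[C@@H](Cc5ccccc5)COC4=O
F5 | step 9 | (4S)-4-benzyl-3-[(2R,3R)-3-ArA-3-hydroxy-2-(3-iodo-4-nitrophenoxy)propanoyl]-1,3-oxazolidin-2-one | COc1cc(cc(Oc2ccc(/C=C/C(=O)NCCC#C[Si](CC)(CC)CC)cc2)c1O[Si](C(C)C)(C(C)C)C(C)C)[C@@H](O)[C@@H](Oc3ccc([N+](=O)[O-])c(I)c3)C(=O)N4[C@@H](Cc5ccccc5)COC4=O
F6 | step 4 | (E)-3-(4-iodophenyl)-N-[4-(triethylsilyl)but-3-yn-1-yl]prop-2-enamide | Ic1ccc(/C=C/C(=O)NCCC#C[Si](CC)(CC)CC)cc1
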